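Even the noon flask, stopped at 1.5 h, ran longer than the violet run, whose last reading came at 25.0 min, so I had to carry those readings well beyond their own range.

| setting | violet | noon | spring | dawn |
|---|---|---|---|---|
| substrate | 0.11 M | 0.11 M | 0.11 M | 0.11 M |
| first nucleophile | 0.44 M | 0.440 M | 0.440 M | 0.440 M |
| second nucleophile | 0.22 M | 0.220 M | 0.220 M | 0.220 M |
| protic impurity | 0.017 M | 0.0330 M | 0.0330 M | 0.0330 M |
| remark | run made earlier |  |  |  |
| time |  | 1.5 h | 2.0 h | 2.5 h |

violet run (percent of the substrate charged)

| time / min | solvolysis product / % | target / % | other capture product / % | substrate / % |
|---|---|---|---|---|
| 5.00 | 1.2 | 0 | 1.6 | 98.5 |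
| 10.0 | 2.7 | 0.9 | 0.2 | 94.7 |
| 15.0 | 4.5 | 0.8 | 1.9 | 93.4 |
| 20.0 | 4.4 | 2.7 | 1.7 | 91.1 |
| 25.0 | 3.2 | 2.1 | 3.6 | 89.5 |

(each reading ± 1 percentage point)

- no earlier run changes the charge of protic impurity; that part of a forecast is a guess

- which of these there is most of at the end, counted by the substrate in it, noon (other capture product / solvolysis product / substrate / target)
- which of these there is most of at the end, counted by the substrate in it, spring (other capture product / solvolysis product / substrate / target)
- which of these there is most of at the end, counted by the substrate in it, dawn (other capture product / solvolysis product / substrate / target)
- final amount of the leader among these, as a percentage of the substrate charged, in noon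
- final amount of the leader among these, as a percentage of the substrate charged, in spring
- final amount of the leader among these, as a percentage of the substrate charged, in dawn

I began with the bench rule, the straight line. The violet run had 89.5 % of its substrate standing at its last reading, a loss of 0.252 h⁻¹ of the charge, as a fraction, and on that line noon ended at 62.2 % and dawn at 37.0 %. But a line takes the same amount each hour from a shrinking pool, and the nucleophiles were charged at 4.00 and 2.00 times the substrate, so I froze something else: k, 0.266 h⁻¹, the share of the remaining substrate lost per hour, a pseudo-first-order constant. The violet reading at 20.0 min gave 0.280 h⁻¹, and both values carry the scatter. Using k in the new flasks was a guess, since their protic impurity was twice the violet charge.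

The border of the line is the product of k and time, which must stay small against unity. It was 0.111 at the end of violet but 0.399 in noon and 0.666 in dawn. My curve left 67.1 % in noon, 58.7 % in spring and 51.4 % in dawn, so the line already stood 4.9 percentage points below it in noon, against a scatter of 1 point. Even in dawn my curve kept more substrate than the 48.6 % it took away, so I expected substrate to lead there however that loss was shared, and my curve stood higher in spring than in dawn.

The forecast put substrate first in noon, spring and dawn, at 63 %, 54 % and 46 %, holding that “no product should exceed the remaining substrate”.

The flasks gave substrate as leader in noon, spring and dawn, at 66.7 %, 58.3 % and 50.9 %, with solvolysis product at 28.8 % in dawn.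

    substrate → intermediate (k = 0.270 h⁻¹)
    first nucleophile + intermediate ⇌ target (K = 30.0 L mol⁻¹, k = 16.0 L mol⁻¹ h⁻¹)
    second nucleophile + intermediate → other capture product (k = 28.0 L mol⁻¹ h⁻¹)
    intermediate → solvolysis product (k = 13.0 h⁻¹)
    second nucleophile + protic impurity → quenched reagent (k = 85.0 L mol⁻¹ h⁻¹)

The neighbour was dawn read on to 6.0 h with its charges unchanged. The same k left 20.2 % of the substrate and the flask held 19.8 %, but by then the substrate was less than what had left it, and the leader had changed: other capture product stood at 20.2 % and solvolysis product at 53.2 %.

(The readings come from a simulation with constants of no real substance; noise was put on by code.)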